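## The problem

CNP0210944.0 (22) is a diaryl ether of two hexasubstituted benzene rings. Ring A is a methyl benzoate (C1 CO2Me, C2 Me, C3 O-aryl, C4 OH, C5 Me, C6 OH) and ring B is a benzoic acid (C1' O-aryl, C2' CHO, C3' OH, C4' Cl, C5' Me, C6' CO2H). The ether oxygen has four ortho neighbours (C2 Me, C4 OH, C2' CHO, C6' CO2H), so joining two finished rings would ask a di-ortho-substituted phenol to displace a leaving group from a di-ortho-substituted arene. There is no stereocentre, so the whole problem is regiochemical: twelve substituents must each reach the right ring carbon.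

The fragile points are:
- the salicylaldehyde and the aryl chloride, both at risk under hydrogenolysis;
- the electron-rich ring B acid, which can decarboxylate in hot acid;
- the methyl ester, which must survive the liberation of the ring B acid;
- ring A itself, which as a free, fully substituted resorcinol invites attack of electrophilic chlorine at its substituted carbons.

The enabling feature is ring B. Its C2'–C5' segment, with the C3' oxygen and the C5' methyl, is C3–C6 of 4-hydroxy-6-methyl-2-pyrone, and C1'/C6' are an oxygen-bearing carbon next to a carboxyl-bearing carbon, that is, an alkynyl ether ester. Ring B can therefore be grown on the ring A oxygen. The two positions this leaves open, C2' and C4', are both ortho to the C3' hydroxyl and can be filled afterwards by electrophilic substitution. Ring A with all its carbon substituents is available as atraric acid (1), which lacks only the C3 oxygen.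

## Retrosynthesis

**22 from 21.** The three O–benzyl bonds (two ring A ethers and the ring B ester) are cut last. Benzyl is chosen because BCl3 with a cation scavenger removes it without touching the aryl chloride, the aldehyde or the methyl ester, which hydrogenolysis could not promise. The precursor 21 has the full skeleton and substitution; the forward step only has to spare the methyl ester.

**21 from 19, and 19 from 18.** The C2'–CHO and C4'–Cl bonds are cut in that order. Both carbons are ortho to the C3' hydroxyl of 18, but C4' is para to the ether oxygen and less crowded, so chlorination is placed first. After it, C2' is the only aromatic C–H left in the molecule and formylation has no choice. Doing both steps after a global deprotection would be one step shorter, but ring A would then be a free resorcinol open to ipso-chlorination and dearomatization. Ring A therefore stays benzylated and only the C3' oxygen is free. Precursor 18 has two fewer substituents.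

**18 from 17.** The C3' O–(4-methoxybenzyl) bond is cut. This oxygen comes from the pyrone and needs a group that leaves with dilute acid while benzyl ethers and the benzyl ester stay; 4-methoxybenzyl does this and keeps the diene electron-rich.

**17 from 13 and 15.** C1'–C2' and C5'–C6' are cut together, which dissolves ring B into the alkynyl ether ester 13 and the pyrone 15. The neighbouring cut, the aryl–O bond, would need a hindered C–O coupling; here that bond already exists on an sp carbon before any ring B substituent is present. The precursors are a protected ring A carrying a three-carbon chain and a one-step pyrone. The forward reaction needs one orientation (ether oxygen next to pyrone C3, ester next to the methyl-bearing carbon) and enough thermal reactivity from a push–pull alkyne.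

**13 from 9, and 9 from 6, 7 and 10.** The alkyne–carboxyl C–C bond is cut back to benzyl chloroformate (10) and a lithium aryloxyacetylide. The O–C(sp) bond is cut back to phenol 6 and trichloroethylene (7) by way of the dichlorovinyl ether 9. This is the standard two-carbon route to alkynyl ethers and needs no metal-catalysed coupling at the crowded phenol. The hindered methyl ester must survive n-BuLi at low temperature.

**6 from 4, 4 from 3, 3 from 1.** The C3–O bond is traced to a C3 formyl group (Baeyer–Villiger oxidation of 4), and the formyl group to the single free position of 1. Bromination followed by hydroxylation was the neighbouring option; it would need a hydroxide coupling or a metalation at a di-ortho-substituted bromide next to an ester. Formylation and peracid oxidation use only classical reactions and the same number of steps.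

**15 from 14.** The 4-O–C bond is cut to commercial 4-hydroxy-6-methyl-2-pyrone (14) and 4-methoxybenzyl chloride.

## Roads not taken

**Alternative 1:** Ring A is cut at C2–C3 and C4–C5 and built as a cyclohexanedione on the ring B oxygen.
- Forward step: the lithium enolate of the aryloxyacetate A1 adds to methyl 2-propanoylbut-2-enoate (A2) in a Michael reaction, and the propanoyl α-carbon then acylates on the acetate ester to give dione A3.
- Merits: the ether bond is made by simple O-alkylation of a ring B phenol. Ring B arrives with its chlorine, so the C2'/C4' chlorination question never arises; in this respect it is better than the chosen plan.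
- Weak points: A3 is one oxidation level short of the arene. Under the basic or oxidative conditions needed to dehydrogenate it, loss of the aryloxy group from C3 also aromatizes the ring, giving 1 and destroying the ether. A2 is a reactive alkylidene β-keto ester that isomerizes and self-condenses. The second ring closure needs a regioselective enolization beside a crowded ketone.
- Comparison: ring A would be synthesized although it can be bought, and the formylation still remains. The chosen plan sets against the chlorine advantage a commercial ring A and no oxidation-level adjustment.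

**Alternative 2:** Ring A is cut at C1–C2 and stored as a pyrone-masked polyketide chain.
- Forward step: Mg(OMe)2 in methanol opens pyrone A4 to the magnesium chelate of triketo ester A5, whose C1 methylene condenses with the C2 methyl ketone to give A6.
- Merits: ring A is closed with its methyl ester and both phenols free, so no ring A protecting groups or late debenzylation are needed. The chlorine is again in place. On protecting-group economy this is better than the chosen plan.
- Weak points: A4 is a 6-(1-aryloxy-2-oxopropyl)pyrone that itself needs several C–C bond formations. In A5 the ketone that must be attacked sits next to the carbon bearing the bulky aryloxy group. Claisen-type closures and relactonization compete with the required aldol.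
- Comparison: the short end game is paid for by a long, uncertain route to A4. The chosen plan spends two benzylations and one deprotection but starts from an intact ring A.

**Alternative 3:** Ring A is cut at C5–C6, C3–C4 and C1–C6 and assembled by a vinylketene–siloxyalkyne benzannulation (Danheiser type).
- Forward step: Et3N converts acid chloride A7 into the aryloxy(vinyl)ketene A8. This adds to siloxyalkyne A9 by [2+2] cycloaddition; 4π ring opening and 6π closure then give phenol A10.
- Merits: a hexasubstituted ring is formed in one pericyclic cascade at moderate temperature. The regiochemistry is dictated by mechanism, the two ring A oxygens come out differentiated, and the chlorine is in place. In temperature and regiochemical certainty it is ahead of the chosen key step.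
- Weak points: A7 is a glutaconic half-ester chloride with acidic γ-hydrogens, so ketene formation competes with dienolate chemistry and ketene dimerization. A7 must be made by alkylating a ring B phenol at a secondary allylic carbon, where SN2' competes. A9 is moisture-sensitive and needs its own synthesis. A silyl ether, an acetal and a tert-butyl ester must still be removed and the formyl group added.
- Comparison: more steps and more fragile intermediates. The chosen plan sets against the milder ring closure a bench-stable ring A, a two-carbon linchpin from trichloroethylene, and a cycloaddition whose orientation is backed by matched polarity.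

Key step: step 7

Remark on the chemistry: rotation about the aryl–O bonds of the diaryl ether is assumed to be fast at room temperature, so 22 has no stereogenic element. Ring A is numbered as in the target throughout (C1 CO2Me, C2 Me, C3, C4 O, C5 Me, C6 O); in this numbering atraric acid has H at C3.

## Route

Step 1
Reactants: 1 atraric acid (methyl 2,4-dihydroxy-3,6-dimethylbenzoate)
Product: 3 methyl 3-formyl-4,6-dihydroxy-2,5-dimethylbenzoate, via chloro(methoxy)methyl arene 2 (not isolated)
Conditions: Cl2CHOMe, TiCl4, CH2Cl2, 0 °C to rt; then aq. HCl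
Reagents that add atoms: dichloromethyl methyl ether, COC(Cl)Cl; water, O
Why: Rieche formylation; C3 is the only free ring position, ortho to the C4 hydroxyl and para to the C6 hydroxyl, and the titanium phenoxide delivers the electrophile there. Hydrolysis of 2 on work-up should give the aldehyde.

Step 2
Reactants: 3 methyl 3-formyl-4,6-dihydroxy-2,5-dimethylbenzoate
Product: 4 methyl 4,6-bis(benzyloxy)-3-formyl-2,5-dimethylbenzoate
Conditions: BnBr, K2CO3, DMF, 60 °C
Reagents that add atoms: benzyl bromide, BrCc1ccccc1
Why: Williamson etherification; warm DMF breaks the hydrogen bonds of both chelated phenols, and the aldehyde and methyl ester are inert to carbonate.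

Step 3
Reactants: 4 methyl 4,6-bis(benzyloxy)-3-formyl-2,5-dimethylbenzoate
Product: 6 methyl 4,6-bis(benzyloxy)-3-hydroxy-2,5-dimethylbenzoate, via aryl formate 5 (not isolated)
Conditions: mCPBA, CH2Cl2, 0 °C to rt; aqueous wash; then K2CO3 (0.2 equiv), MeOH, rt
Reagents that add atoms: mCPBA, OOC(=O)c1cccc(Cl)c1
Why: Baeyer–Villiger (Dakin-type) oxidation; the aryl group has benzyloxy groups ortho and para to the formyl carbon and should migrate in preference to hydride. Mild methanolysis of formate 5 frees the phenol without affecting the hindered methyl ester.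

Step 4
Reactants: 6 methyl 4,6-bis(benzyloxy)-3-hydroxy-2,5-dimethylbenzoate; 7 trichloroethylene
Product: 9 methyl 4,6-bis(benzyloxy)-3-{[(E)-1,2-dichloroethenyl]oxy}-2,5-dimethylbenzoate, via dichloroacetylene 8 (not isolated)
Conditions: K2CO3, DMF, 70 °C
Reagents that add atoms: none
Why: Base-induced elimination from trichloroethylene gives dichloroacetylene, to which the phenoxide adds in anti fashion to give the (E)-dichlorovinyl ether. This standard entry to alkynyl ethers works on hindered phenoxides because the electrophile is a linear sp carbon.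

Step 5
Reactants: 9 methyl 4,6-bis(benzyloxy)-3-{[(E)-1,2-dichloroethenyl]oxy}-2,5-dimethylbenzoate; 10 benzyl chloroformate
Product: 13 methyl 4,6-bis(benzyloxy)-3-{[3-(benzyloxy)-3-oxoprop-1-yn-1-yl]oxy}-2,5-dimethylbenzoate, via chloroethynyl ether 11 (not isolated), via lithium aryloxyacetylide 12 (not isolated)
Conditions: n-BuLi (2.1 equiv), THF, −78 °C; then ClCO2Bn, −78 to −20 °C
Reagents that add atoms: none
Why: Deprotonation and β-elimination give chloroalkyne 11, lithium–chlorine exchange gives acetylide 12, and C-acylation with the chloroformate gives the propiolate (dichlorovinyl ether route to alkynyl ethers). The methyl ester lies between two ortho substituents and is twisted out of conjugation, so fast vinyl deprotonation at −78 °C should outrun addition to it.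

Step 6
Reactants: 14 4-hydroxy-6-methyl-2H-pyran-2-one
Product: 15 4-[(4-methoxybenzyl)oxy]-6-methyl-2H-pyran-2-one
Conditions: 4-MeOC6H4CH2Cl, K2CO3, Bu4NI (cat.), DMF, 50 °C
Reagents that add atoms: 4-methoxybenzyl chloride, COc1ccc(CCl)cc1
Why: O-alkylation of the vinylogous acid; the pyronate reacts with benzylic halides mainly at the 4-oxygen to give the 4-alkoxy-2-pyrone.

Step 7
Reactants: 13 methyl 4,6-bis(benzyloxy)-3-{[3-(benzyloxy)-3-oxoprop-1-yn-1-yl]oxy}-2,5-dimethylbenzoate; 15 4-[(4-methoxybenzyl)oxy]-6-methyl-2H-pyran-2-one
Product: 17 methyl 4,6-bis(benzyloxy)-3-{2-[(benzyloxy)carbonyl]-5-[(4-methoxybenzyl)oxy]-3-methylphenoxy}-2,5-dimethylbenzoate, via bicyclic lactone 16 (not isolated)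
Conditions: 15 (3 equiv), 2,6-di-tert-butyl-4-methylphenol (cat.), 1,2-dichlorobenzene, 170–180 °C, sealed tube
Reagents that add atoms: none
Why: Proposed new method: 2-pyrones are known to add acetylenic esters across C3 and C6 and to lose CO2 from the bridged lactone, but an alkynyl ether ester has not served as the 2π partner; the reasoning is that 13 is electrophilic at its oxygen-bearing β-carbon and nucleophilic at its ester-bearing α-carbon, which matches 15 (nucleophilic at C3, electrophilic at C6), so normal and inverse frontier-orbital pairings lead to the same asynchronous concerted [4+2] transition state with the C3–Cβ bond leading. Ring B is closed by this intermolecular suprafacial [4π+2π] cycloaddition, which forms C1'–C2' and C5'–C6' and gives the 2-oxabicyclo[2.2.2]octadienone 16; retro-[4+2] loss of CO2 at the reaction temperature then makes the ring aromatic. The two bridgehead stereocentres of 16 are locked relative to each other by the bicycle, arise as a racemate and vanish with the CO2, so no stereocontrol is needed. The selectivity that matters is orientation: the ether oxygen must end next to the pyrone C3–H (C2') and the benzyl ester next to the methyl-bearing carbon (C5'), and the matched polarization secures this. Chemoselectivity rests on ring A being hexasubstituted and on the thermal inertness of its benzyl ethers, the methyl ester and the aryl–O–C(sp) unit, which has no β-hydrogen and so no retro-ene path to a ketene. Excess 15 and a radical inhibitor are meant to offset the low rate expected of a push–pull alkyne.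

Step 8
Reactants: 17 methyl 4,6-bis(benzyloxy)-3-{2-[(benzyloxy)carbonyl]-5-[(4-methoxybenzyl)oxy]-3-methylphenoxy}-2,5-dimethylbenzoate
Product: 18 methyl 4,6-bis(benzyloxy)-3-{2-[(benzyloxy)carbonyl]-5-hydroxy-3-methylphenoxy}-2,5-dimethylbenzoate
Conditions: TFA, anisole, CH2Cl2, 0 °C
Reagents that add atoms: none
Why: Acidolysis of the aryl 4-methoxybenzyl ether with cation capture by anisole; plain benzyl ethers and the benzyl ester do not ionize under dilute cold TFA.

Step 9
Reactants: 18 methyl 4,6-bis(benzyloxy)-3-{2-[(benzyloxy)carbonyl]-5-hydroxy-3-methylphenoxy}-2,5-dimethylbenzoate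
Product: 19 methyl 4,6-bis(benzyloxy)-3-{2-[(benzyloxy)carbonyl]-4-chloro-5-hydroxy-3-methylphenoxy}-2,5-dimethylbenzoate
Conditions: SO2Cl2 (1.0 equiv), Et2O, 0 °C
Reagents that add atoms: sulfuryl chloride, O=S(=O)(Cl)Cl
Why: Electrophilic chlorination ortho to the free phenol; C4' is also para to the ether oxygen and flanked only by OH and Me, whereas C2' is wedged between the hydroxyl and the perpendicular 2,6-disubstituted aryloxy group. Ring A is fully substituted and still benzylated, so it offers no site for substitution or dienone formation.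

Step 10
Reactants: 19 methyl 4,6-bis(benzyloxy)-3-{2-[(benzyloxy)carbonyl]-4-chloro-5-hydroxy-3-methylphenoxy}-2,5-dimethylbenzoate
Product: 21 methyl 4,6-bis(benzyloxy)-3-{2-[(benzyloxy)carbonyl]-4-chloro-6-formyl-5-hydroxy-3-methylphenoxy}-2,5-dimethylbenzoate, via hydroxymethyl phenol 20 (not isolated)
Conditions: MgCl2, Et3N, (CH2O)n, MeCN, reflux
Reagents that add atoms: paraformaldehyde (as formaldehyde), C=O
Why: Magnesium-mediated ortho-formylation (Casnati–Skattebøl); the magnesium phenoxide delivers formaldehyde to C2', the only aromatic C–H left, and the benzylic alkoxide 20 is oxidized to the aldehyde by hydride transfer to a second formaldehyde. The basic, Lewis-acid-poor medium leaves benzyl ethers and both esters alone.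

Step 11
Reactants: 21 methyl 4,6-bis(benzyloxy)-3-{2-[(benzyloxy)carbonyl]-4-chloro-6-formyl-5-hydroxy-3-methylphenoxy}-2,5-dimethylbenzoate
Product: 22 3-chloro-6-[2,4-dihydroxy-5-(methoxycarbonyl)-3,6-dimethylphenoxy]-5-formyl-4-hydroxy-2-methylbenzoic acid (CNP0210944.0)
Conditions: BCl3, C6HMe5, CH2Cl2, −78 to 0 °C; then H2O
Reagents that add atoms: none
Why: Lewis-acid debenzylation with pentamethylbenzene as benzyl cation trap should cleave both aryl benzyl ethers and the benzyl ester. The aryl chloride, aldehyde and diaryl ether are inert, and the methyl ester is not cleaved by BCl3 at or below 0 °C, so the hydrogenolysis that would endanger C–Cl and CHO is avoided.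

## Compound list

1 | atraric acid (methyl 2,4-dihydroxy-3,6-dimethylbenzoate) | COC(=O)c1c(C)cc(O)c(C)c1O | starting material
2 | methyl 3-[chloro(methoxy)methyl]-4,6-dihydroxy-2,5-dimethylbenzoate (racemic; titanium-bound in the flask) | COC(=O)c1c(C)c(C(Cl)OC)c(O)c(C)c1O | intermediate
3 | methyl 3-formyl-4,6-dihydroxy-2,5-dimethylbenzoate | COC(=O)c1c(C)c(C=O)c(O)c(C)c1O | intermediate
4 | methyl 4,6-bis(benzyloxy)-3-formyl-2,5-dimethylbenzoate | COC(=O)c1c(C)c(C=O)c(OCc2ccccc2)c(C)c1OCc3ccccc3 | intermediate
5 | methyl 4,6-bis(benzyloxy)-3-(formyloxy)-2,5-dimethylbenzoate | COC(=O)c1c(C)c(OC=O)c(OCc2ccccc2)c(C)c1OCc3ccccc3 | intermediate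
6 | methyl 4,6-bis(benzyloxy)-3-hydroxy-2,5-dimethylbenzoate | COC(=O)c1c(C)c(O)c(OCc2ccccc2)c(C)c1OCc3ccccc3 | intermediate
7 | trichloroethylene | ClC=C(Cl)Cl | starting material
8 | dichloroacetylene | ClC#CCl | intermediate
9 | methyl 4,6-bis(benzyloxy)-3-{[(E)-1,2-dichloroethenyl]oxy}-2,5-dimethylbenzoate | COC(=O)c1c(C)c(O/C(Cl)=C\Cl)c(OCc2ccccc2)c(C)c1OCc3ccccc3 | intermediate
10 | benzyl chloroformate | O=C(Cl)OCc1ccccc1 | starting material
11 | methyl 4,6-bis(benzyloxy)-3-[(chloroethynyl)oxy]-2,5-dimethylbenzoate | COC(=O)c1c(C)c(OC#CCl)c(OCc2ccccc2)c(C)c1OCc3ccccc3 | intermediate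
12 | lithium acetylide of methyl 4,6-bis(benzyloxy)-3-(ethynyloxy)-2,5-dimethylbenzoate | COC(=O)c1c(C)c(OC#C[Li])c(OCc2ccccc2)c(C)c1OCc3ccccc3 | intermediate
13 | methyl 4,6-bis(benzyloxy)-3-{[3-(benzyloxy)-3-oxoprop-1-yn-1-yl]oxy}-2,5-dimethylbenzoate | COC(=O)c1c(C)c(OC#CC(=O)OCc2ccccc2)c(OCc3ccccc3)c(C)c1OCc4ccccc4 | intermediate
14 | 4-hydroxy-6-methyl-2H-pyran-2-one | Cc1cc(O)cc(=O)o1 | starting material
15 | 4-[(4-methoxybenzyl)oxy]-6-methyl-2H-pyran-2-one | Cc1cc(OCc2ccc(OC)cc2)cc(=O)o1 | intermediate
16 | benzyl 5-[2,4-bis(benzyloxy)-5-(methoxycarbonyl)-3,6-dimethylphenoxy]-8-[(4-methoxybenzyl)oxy]-1-methyl-3-oxo-2-oxabicyclo[2.2.2]octa-5,7-diene-6-carboxylate (racemic; bridgeheads fixed by the bicycle) | CC12OC(=O)C(C(OCc3ccc(OC)cc3)=C1)C(Oc4c(C)c(C(=O)OC)c(OCc5ccccc5)c(C)c4OCc6ccccc6)=C2C(=O)OCc7ccccc7 | intermediate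
17 | methyl 4,6-bis(benzyloxy)-3-{2-[(benzyloxy)carbonyl]-5-[(4-methoxybenzyl)oxy]-3-methylphenoxy}-2,5-dimethylbenzoate | COC(=O)c1c(C)c(Oc2cc(OCc3ccc(OC)cc3)cc(C)c2C(=O)OCc4ccccc4)c(OCc5ccccc5)c(C)c1OCc6ccccc6 | intermediate
18 | methyl 4,6-bis(benzyloxy)-3-{2-[(benzyloxy)carbonyl]-5-hydroxy-3-methylphenoxy}-2,5-dimethylbenzoate | COC(=O)c1c(C)c(Oc2cc(O)cc(C)c2C(=O)OCc3ccccc3)c(OCc4ccccc4)c(C)c1OCc5ccccc5 | intermediate
19 | methyl 4,6-bis(benzyloxy)-3-{2-[(benzyloxy)carbonyl]-4-chloro-5-hydroxy-3-methylphenoxy}-2,5-dimethylbenzoate | COC(=O)c1c(C)c(Oc2cc(O)c(Cl)c(C)c2C(=O)OCc3ccccc3)c(OCc4ccccc4)c(C)c1OCc5ccccc5 | intermediate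
20 | methyl 4,6-bis(benzyloxy)-3-{2-[(benzyloxy)carbonyl]-4-chloro-5-hydroxy-6-(hydroxymethyl)-3-methylphenoxy}-2,5-dimethylbenzoate (magnesium-bound in the flask) | COC(=O)c1c(C)c(Oc2c(CO)c(O)c(Cl)c(C)c2C(=O)OCc3ccccc3)c(OCc4ccccc4)c(C)c1OCc5ccccc5 | intermediate
21 | methyl 4,6-bis(benzyloxy)-3-{2-[(benzyloxy)carbonyl]-4-chloro-6-formyl-5-hydroxy-3-methylphenoxy}-2,5-dimethylbenzoate | COC(=O)c1c(C)c(Oc2c(C=O)c(O)c(Cl)c(C)c2C(=O)OCc3ccccc3)c(OCc4ccccc4)c(C)c1OCc5ccccc5 | intermediate
22 | 3-chloro-6-[2,4-dihydroxy-5-(methoxycarbonyl)-3,6-dimethylphenoxy]-5-formyl-4-hydroxy-2-methylbenzoic acid (CNP0210944.0) | COC(=O)c1c(C)c(Oc2c(C=O)c(O)c(Cl)c(C)c2C(=O)O)c(O)c(C)c1O | target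

## Step count and risks

Total: 11 steps. Longest linear sequence: 10 steps (steps 1–5 and 7–11, from 1 to 22); step 6 is a one-step branch.

**Step 7 (key step, proposed new method).**
- What may go wrong: the cycloaddition may be too slow, because oxygen donation into the alkyne lowers its dienophilicity. At the temperature then needed, the alkynyl ether may oligomerize or be hydrated by traces of water, and the 4-methoxybenzyl group may migrate or be lost from the pyrone. Misorientation is the less likely failure.
- Fallback (known chemistry, sets out from 6, returns at 17): the ether bond is made directly on a ring B that still lacks its C2' substituent, so the electrophile has only one ortho group. Orsellinic acid is esterified with BnBr and KHCO3 in DMF to benzyl 2,4-dihydroxy-6-methylbenzoate F1. The non-chelated 4-hydroxyl is alkylated with 4-methoxybenzyl chloride and K2CO3 to give benzyl 2-hydroxy-4-[(4-methoxybenzyl)oxy]-6-methylbenzoate F2. The chelated phenol is converted with Tf2O and pyridine into aryl triflate F3. Palladium-catalysed C–O coupling of 6 with F3 (Pd2(dba)3, t-BuXPhos, K3PO4, toluene, 100 °C; Buchwald–Hartwig diaryl ether synthesis) then gives 17.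

**Step 5.**
- What may go wrong: n-BuLi may add to the ring A methyl ester or deprotonate the C2 methyl group before the vinyl deprotonation and chlorine–lithium exchange are complete, and excess base may consume the chloroformate.
- Fallback (sets out from 6, returns at 13): no organolithium is used while the alkyne is built. DABCO-catalysed conjugate addition of 6 to benzyl propiolate gives the (E)-3-aryloxyacrylate F4. Bromine addition gives dibromide F5, which loses HBr with Et3N to give the (Z)-2-bromo-3-aryloxyacrylate F6. Anti-dehydrobromination of this β-bromovinyl ether with lithium 2,2,6,6-tetramethylpiperidide at −78 °C, the classical elimination route to alkynyl ethers, gives 13.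

**Step 9.**
- What may go wrong: site selectivity between C4' and C2' may be poor, since both are ortho to the phenol, or a second chlorine may enter.
- Fallback (sets out from 18, returns at 19): control is moved from the phenol to the ether oxygen. Silylation with i-Pr3SiCl and imidazole gives triisopropylsilyl ether F7, in which C2' lies between two bulky oxygen substituents and para attack relative to the diaryl ether oxygen should dominate. Chlorination with N-chlorosuccinimide and catalytic acid gives F8, and Bu4NF returns 19.

**Step 10.**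
- What may go wrong: the phenoxide is deactivated by the ortho chlorine and the para ester, and C2' is crowded, so the reaction may stall before or at the hydroxymethyl stage.
- Fallback (sets out from 19, returns at 21): the carbon is delivered intramolecularly. O-allylation with allyl bromide and K2CO3 gives allyl ether F9. Claisen rearrangement at about 190 °C in N,N-diethylaniline can end only at C2', since the other ortho carbon bears chlorine and the para carbon the ester, and gives the 2'-allyl phenol F10. Isomerization with RuHCl(CO)(PPh3)3 gives the (E)-propenyl phenol F11. Lemieux–Johnson cleavage (OsO4 cat., NaIO4, 2,6-lutidine, dioxane–H2O) gives 21.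

## Further compounds

F1 | step 7 | benzyl 2,4-dihydroxy-6-methylbenzoate | Cc1cc(O)cc(O)c1C(=O)OCc2ccccc2
F2 | step 7 | benzyl 2-hydroxy-4-[(4-methoxybenzyl)oxy]-6-methylbenzoate | Cc1cc(OCc2ccc(OC)cc2)cc(O)c1C(=O)OCc3ccccc3
F3 | step 7 | benzyl 4-[(4-methoxybenzyl)oxy]-6-methyl-2-{[(trifluoromethyl)sulfonyl]oxy}benzoate | Cc1cc(OCc2ccc(OC)cc2)cc(OS(=O)(=O)C(F)(F)F)c1C(=O)OCc3ccccc3
F4 | step 5 | methyl 4,6-bis(benzyloxy)-3-{[(1E)-3-(benzyloxy)-3-oxoprop-1-en-1-yl]oxy}-2,5-dimethylbenzoate | COC(=O)c1c(C)c(O/C=C/C(=O)OCc2ccccc2)c(OCc3ccccc3)c(C)c1OCc4ccccc4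
F5 | step 5 | methyl 4,6-bis(benzyloxy)-3-[3-(benzyloxy)-1,2-dibromo-3-oxopropoxy]-2,5-dimethylbenzoate (racemic anti adduct; both centres are lost in the next operation) | COC(=O)c1c(C)c(OC(Br)C(Br)C(=O)OCc2ccccc2)c(OCc3ccccc3)c(C)c1OCc4ccccc4
F6 | step 5 | methyl 4,6-bis(benzyloxy)-3-{[(1Z)-3-(benzyloxy)-2-bromo-3-oxoprop-1-en-1-yl]oxy}-2,5-dimethylbenzoate | COC(=O)c1c(C)c(O/C=C(\Br)C(=O)OCc2ccccc2)c(OCc3ccccc3)c(C)c1OCc4ccccc4
F7 | step 9 | methyl 4,6-bis(benzyloxy)-3-{2-[(benzyloxy)carbonyl]-3-methyl-5-[(triisopropylsilyl)oxy]phenoxy}-2,5-dimethylbenzoate | COC(=O)c1c(C)c(Oc2cc(O[Si](C(C)C)(C(C)C)C(C)C)cc(C)c2C(=O)OCc3ccccc3)c(OCc4ccccc4)c(C)c1OCc5ccccc5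
F8 | step 9 | methyl 4,6-bis(benzyloxy)-3-{2-[(benzyloxy)carbonyl]-4-chloro-3-methyl-5-[(triisopropylsilyl)oxy]phenoxy}-2,5-dimethylbenzoate | COC(=O)c1c(C)c(Oc2cc(O[Si](C(C)C)(C(C)C)C(C)C)c(Cl)c(C)c2C(=O)OCc3ccccc3)c(OCc4ccccc4)c(C)c1OCc5ccccc5
F9 | step 10 | methyl 3-{5-(allyloxy)-2-[(benzyloxy)carbonyl]-4-chloro-3-methylphenoxy}-4,6-bis(benzyloxy)-2,5-dimethylbenzoate | COC(=O)c1c(C)c(Oc2cc(OCC=C)c(Cl)c(C)c2C(=O)OCc3ccccc3)c(OCc4ccccc4)c(C)c1OCc5ccccc5
F10 | step 10 | methyl 3-{6-allyl-2-[(benzyloxy)carbonyl]-4-chloro-5-hydroxy-3-methylphenoxy}-4,6-bis(benzyloxy)-2,5-dimethylbenzoate | COC(=O)c1c(C)c(Oc2c(CC=C)c(O)c(Cl)c(C)c2C(=O)OCc3ccccc3)c(OCc4ccccc4)c(C)c1OCc5ccccc5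
F11 | step 10 | methyl 4,6-bis(benzyloxy)-3-{2-[(benzyloxy)carbonyl]-4-chloro-5-hydroxy-3-methyl-6-[(1E)-prop-1-en-1-yl]phenoxy}-2,5-dimethylbenzoate | COC(=O)c1c(C)c(Oc2c(/C=C/C)c(O)c(Cl)c(C)c2C(=O)OCc3ccccc3)c(OCc4ccccc4)c(C)c1OCc5ccccc5
A1 | alternative 1 | tert-butyl 3-chloro-6-(2-methoxy-2-oxoethoxy)-4-(methoxymethoxy)-2-methylbenzoate | COC(=O)COc1cc(OCOC)c(Cl)c(C)c1C(=O)OC(C)(C)C
A2 | alternative 1 | methyl 2-propanoylbut-2-enoate (E/Z mixture) | CC=C(C(=O)CC)C(=O)OC
A3 | alternative 1 | methyl 5-{2-[(tert-butoxy)carbonyl]-4-chloro-5-(methoxymethoxy)-3-methylphenoxy}-3,6-dimethyl-2,4-dioxocyclohexane-1-carboxylate (mixture of diastereomers and enol forms) | COC(=O)C1C(C)C(Oc2cc(OCOC)c(Cl)c(C)c2C(=O)OC(C)(C)C)C(=O)C(C)C1=O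
A4 | alternative 2 | tert-butyl 3-chloro-6-{[1-(4-hydroxy-5-methyl-2-oxo-2H-pyran-6-yl)-2-oxopropyl]oxy}-4-(methoxymethoxy)-2-methylbenzoate (racemic) | CC(=O)C(Oc1cc(OCOC)c(Cl)c(C)c1C(=O)OC(C)(C)C)c2oc(=O)cc(O)c2C
A5 | alternative 2 | methyl 6-{2-[(tert-butoxy)carbonyl]-4-chloro-5-(methoxymethoxy)-3-methylphenoxy}-4-methyl-3,5,7-trioxooctanoate (magnesium chelate in the flask; mixture of diastereomers and enol forms) | COC(=O)CC(=O)C(C)C(=O)C(Oc1cc(OCOC)c(Cl)c(C)c1C(=O)OC(C)(C)C)C(C)=O
A6 | alternative 2 | methyl 3-{2-[(tert-butoxy)carbonyl]-4-chloro-5-(methoxymethoxy)-3-methylphenoxy}-4,6-dihydroxy-2,5-dimethylbenzoate | COC(=O)c1c(C)c(Oc2cc(OCOC)c(Cl)c(C)c2C(=O)OC(C)(C)C)c(O)c(C)c1O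
A7 | alternative 3 | methyl (2E)-4-{2-[(tert-butoxy)carbonyl]-4-chloro-5-(methoxymethoxy)-3-methylphenoxy}-5-chloro-3-methyl-5-oxopent-2-enoate (racemic) | COC(=O)/C=C(\C)C(Oc1cc(OCOC)c(Cl)c(C)c1C(=O)OC(C)(C)C)C(Cl)=O
A8 | alternative 3 | methyl (2E)-4-{2-[(tert-butoxy)carbonyl]-4-chloro-5-(methoxymethoxy)-3-methylphenoxy}-3-methyl-5-oxopenta-2,4-dienoate (the aryloxy(vinyl)ketene) | COC(=O)/C=C(\C)C(Oc1cc(OCOC)c(Cl)c(C)c1C(=O)OC(C)(C)C)=C=O
A9 | alternative 3 | triisopropyl(prop-1-yn-1-yloxy)silane | CC#CO[Si](C(C)C)(C(C)C)C(C)C
A10 | alternative 3 | methyl 3-{2-[(tert-butoxy)carbonyl]-4-chloro-5-(methoxymethoxy)-3-methylphenoxy}-6-hydroxy-2,5-dimethyl-4-[(triisopropylsilyl)oxy]benzoate | COC(=O)c1c(C)c(Oc2cc(OCOC)c(Cl)c(C)c2C(=O)OC(C)(C)C)c(O[Si](C(C)C)(C(C)C)C(C)C)c(C)c1O
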